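The runs are calculated with constants of no real substance; noise was put on by code.

- The flask holds 13 mM of starting material and 2.9 mol% of free catalyst, which is 0.377 mM, under gas held at 2.0 mM. The dawn run shows a competitor: at 6.00 h it held 34.5% target and 0.7% starting material, so 64.8% had left by a side path.

| flask | starting material | gas phase | free catalyst | remark | time |
|---|---|---|---|---|---|
| summer | 6.5 mM | 2 mM (held) | 2.9 mol% | run made earlier |  |
| dawn | 26 mM | 2 mM (held) | 2.9 mol% | run made earlier |  |
| spring | 13 mM | 2 mM (held) | 1.4 mol% | run made earlier |  |
| flask | 13 mM | 2.0 mM (held) | 2.9 mol% |  | 5.0 h |

| run | time / h | target / % | starting material / % |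
|---|---|---|---|
| summer | 1.33 | 11.7 | 48.4 |
| summer | 2.50 | 16.5 | 32.1 |
| summer | 4.00 | 20.6 | 21.7 |
| summer | 5.00 | 23.4 | 16.5 |
| summer | 6.00 | 25.2 | 14.8 |
| dawn | 0.500 | 14.0 | 37.7 |
| dawn | 0.833 | 20.6 | 24.9 |
| dawn | 1.50 | 25.5 | 13.7 |
| dawn | 3.00 | 31.9 | 4.7 |
| dawn | 6.00 | 34.5 | 0.7 |
| spring | 1.33 | 8.7 | 33.8 |
| spring | 2.50 | 12.5 | 20.1 |
| spring | 4.00 | 14.4 | 12.4 |
| spring | 5.00 | 16.4 | 10.2 |
| spring | 6.00 | 17.1 | 8.3 |

(standard deviation of a reading: 0.5 percentage points)

- how much target there is at 5.0 h, in percent of the starting material charged
- the change that raises the amount of target at 5.0 h, in percent of the starting material charged most ("none" if none brings more than 2 percentage points) (green / teal / ochre / none)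
- amount of target at 5.0 h, in percent of the starting material charged, after teal

- green: doubling the saturation concentration of gas phase, all else as stated
- teal: doubling the transfer coefficient of the gas phase, all else as stated
- ochre: doubling the amount of free catalyst, all else as stated

- at the start none of the gas phase is in solution

- I wrote S for the starting material and Q for its charge. I assumed a target step first order in S and in catalyst, with gas in solution keeping pace, and a side path second order in S. At one loading, catalyst is proportional to Q, so both terms in the fall of S/Q carry one factor Q, and time enters through Qt.
- For this flask Qt is 234 M·s. I called this product the dose, charge times time; under those assumptions, equal dose at equal loading means equal percentages.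
- I tested this first. The summer run at 6.00 h and the dawn run at 1.50 h share a dose of 140 M·s, and their target readings, 25.2% and 25.5%, differ by less than the scatter of 0.5 percentage points.
- The flask has the same loading, and its dose lies between the dawn readings at 1.50 h and 3.00 h. Interpolating in the logarithm of dose, I committed to 30.2%.
- The weak link was that dose ignores anything running on the clock, such as gas entering solution. So I compared the dawn reading at 0.500 h with the summer run interpolated to the same dose, 14.8%. The gap of 0.8 points stays below the 2 points mark, so I expected teal to add little.
- The spring run, at about half this loading, read 16.4% at 5.00 h, 14 points below my figure. No run varied the gas, so I could put no figure on green, the doubling of the saturation concentration of gas phase, and I chose ochre on the spring comparison.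
- The forecast gave 29%, ochre as the best change and 30% after teal, judging that “gas transfer barely limits”.
- The flask gave 29.8%. Ochre added 18 points, green 16 points and teal 0.13 points, which left 29.9% after teal, and ochre came out best.

    gas phase ⇌ dissolved gas, rate k1*(csat - [dissolved gas]) (kL = 2.69 min⁻¹)
    starting material + dissolved gas + free catalyst → free catalyst + target (k = 5750 L² mol⁻² min⁻¹)
    2 starting material → homo dimer (k = 0.774 L mol⁻¹ min⁻¹)
    dissolved gas → decomposed reagent (k = 0.00498 min⁻¹)
    dissolved gas + free catalyst → spent catalyst (k = 0.452 L mol⁻¹ min⁻¹)

- The neighbouring flask is this same flask read at 80 min. Its dose is 62.4 M·s, between the first two dawn readings, and the same interpolation gave 17.7% target and 30.5% starting material. The neighbour reading held 93.1% free catalyst, 17.8% target and 30% starting material.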